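4 questions are asked of these flasks, and one quantity read from the runs serves the last two of them.

all flasks: free catalyst 0.0400 M
- larch: substrate 0.400 M; coupling partner 0.600 M
- cedar: substrate 0.240 M; coupling partner 0.440 M
- maple: substrate 0.400 M; coupling partner 0.300 M
- oak: substrate 0.400 M; coupling partner 0.600 M; product 0.200 M
- alder: substrate 0.400 M; coupling partner 0.170 M; time 5.0 min

| larch run: time / min | larch run: [product] / M | cedar run: time / min | cedar run: [product] / M | maple run: time / min | maple run: [product] / M | oak run: time / min | oak run: [product] / M |
|---|---|---|---|---|---|---|---|
| 0.18 | 0.009 | 0.18 | 0.006 | 0.18 | 0.004 | 0.18 | 0.211 |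
| 0.54 | 0.027 | 0.54 | 0.009 | 0.54 | 0.012 | 0.54 | 0.225 |
| 1.0 | 0.052 | 1.0 | 0.025 | 1.0 | 0.030 | 1.0 | 0.248 |
| 1.6 | 0.085 | 1.6 | 0.035 | 1.6 | 0.038 | 1.6 | 0.272 |
| 2.4 | 0.105 | 2.4 | 0.054 | 2.4 | 0.067 | 2.4 | 0.310 |
| 3.2 | 0.131 | 3.2 | 0.074 | 3.2 | 0.081 | 3.2 | 0.332 |
| 4.0 | 0.150 | 4.0 | 0.089 | 4.0 | 0.090 | 4.0 | 0.350 |
| 5.0 | 0.168 | 5.0 | 0.096 | 5.0 | 0.111 | 5.0 | 0.366 |

(readings scatter by 0.003 M)

- Overall: substrate + coupling partner -> product, with free catalyst as catalyst.
- Constant volume, constant temperature.
- What is held in complexes is read along with the free species.
- An order is taken over about fifteen percent of the charge, up and down.

1. the exponent of [substrate] in the starting rate at the charge of the larch run (at the point where two percent of the substrate have become product) (one fixed amount of product, the same in the runs compared)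
2. the exponent of [coupling partner] in the starting rate at the charge of the larch run (at the point where two percent of the substrate have become product)
3. the cedar run starts with 0.160 M less of substrate and of coupling partner than the larch run, and with no product. Compared where both hold the same amount of substrate, once fifteen percent of what the cedar run was charged with has turned into product, is the cedar run faster, slower or alike (within a tenth)?
4. product in the alder run at 5.0 min, as a share of the substrate charged

The quantity I carry is the k that makes the plain law, rate = k·c(substrate)·c(coupling partner), when integrated over a run, return the product newly made at that run's last reading. In the cedar run this gives 0.265 M⁻¹ min⁻¹, and I call it the working constant. One standard deviation of that last reading moves it by 0.0121 M⁻¹ min⁻¹. The larch run, with 0.168 M made, gives 0.216 M⁻¹ min⁻¹, which is lower than the cedar value. The maple run gives 0.274 M⁻¹ min⁻¹, close to cedar. The oak run, charged with 0.200 M of product, makes 0.166 M of new product and gives 0.212 M⁻¹ min⁻¹, close to larch. The oak value stands within 0.00400 M⁻¹ min⁻¹ of the larch value, so product put in at the start shows no effect on this constant, while the cedar and maple values, higher than larch, come from smaller charges, so that gap mixes charge with history and does not answer the third question.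

Now turn the third question round and ask what the verdict alike would require. The cedar charge is the larch charge less 0.160 M in both reagents, so at equal substrate the two runs also hold equal coupling partner, and they differ in history, since the larch run has by then made 0.160 M more. Alike would therefore need the larch run, where it passes through the cedar charge, to show the same constant as the early cedar run. Between its last two readings the larch run goes through that substrate level, and the same integrated law over that interval gives 0.170 M⁻¹ min⁻¹, while the cedar run up to 2.4 min gives 0.258 M⁻¹ min⁻¹, which is higher, at a reading ratio of 1.52. One standard deviation in either larch reading moves that interval value by about 0.0284 M⁻¹ min⁻¹, so the comparison is thin, but it leans one way, and my own answer is faster. For the alder run, where coupling partner is the limiting reagent, I would put in the cedar constant as a low estimate, which gives 16.2% of the substrate charged.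

The forecast says 0.9 for substrate, 0.8 for coupling partner, faster for cedar and 17% for alder, a little above my estimate. It reads the downward drift within runs to mean that “the catalyst is probably dying slowly”.

The flask gives 0.81, 0.81, faster and 18.1%, from these steps:

    free catalyst + substrate → loaded catalyst + by-product (3.702 M⁻¹ min⁻¹)
    loaded catalyst + coupling partner → product + free catalyst (3.708 M⁻¹ min⁻¹)
    substrate + coupling partner → product (0.1536 M⁻¹ min⁻¹)
    free catalyst + by-product ⇌ catalyst-by-product complex, settled at all times (149.0 M⁻¹)

At equal substrate the cedar run goes 1.4 times as fast as the larch run. With the association of free catalyst and by-product removed, that ratio drops from 1.4 to 0.97, which is alike, so the complex is what separates the runs. The alder run, with 0.0725 M of product made at 5.0 min, has a working constant of 0.309 M⁻¹ min⁻¹, higher than the cedar value.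

(The readings are simulated with constants of no real substance; the scatter is artificial.)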